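**Retrosynthetic overview**
1. Target 15, a (2S)-flavanone, is traced back through its tetrakis-MOM ether 14 to flavone 12; C2 is set by enantioselective copper hydride 1,4-reduction of the C2=C3 bond.
2. Ring C of 12 is cut at C3–C4 and O1–C2 into salicylaldehyde 3 (ring A with O1, C8a, C4a, C4) and β-keto sulfoxonium ylide 10 (ring B with C2, C3); one rhodium-catalysed C–H annulation makes both bonds.
3. Enabling feature: on ring A the oxygen O1 (on C8a) is ortho to C4a, which carries C4. The precursor is therefore a salicylaldehyde whose phenoxide guides rhodium into the formyl C–H bond and then closes onto C2. Ring A is a symmetric 3,5-diprenylphloroglucinol, so its two ortho oxygens are equivalent and either may become O1.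
4. Rings A and B are bought as arenes (2,4,6-trihydroxybenzaldehyde, resorcinol) and prenylated by C-alkylation and by directed ortho-lithiation; ring C is the only ring built, in step 7.

Key step: step 7

Remark: the stereocentre of the target is C2 of the flavanone; with O1 > C1' > C3 > H its descriptor is (S).

**Route**

Step 1
Reactants: 1 2,4,6-trihydroxybenzaldehyde
Product: 2 2,4,6-trihydroxy-3,5-bis(3-methylbut-2-en-1-yl)benzaldehyde
Conditions: prenyl bromide (2.1 equiv), 10% aq KOH, 0 °C to rt
Reagents that add atoms: prenyl bromide (1-bromo-3-methylbut-2-ene), CC(C)=CCBr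
Why: Alkylation of the ambident phloroglucinol phenolate in water, where hydrogen bonding to the oxygens steers prenyl bromide to carbon, should functionalise the two equivalent free ring positions C3 and C5 (direct C-prenylation of an acylphloroglucinol).

Step 2
Reactants: 2 2,4,6-trihydroxy-3,5-bis(3-methylbut-2-en-1-yl)benzaldehyde
Product: 3 2-hydroxy-4,6-bis(methoxymethoxy)-3,5-bis(3-methylbut-2-en-1-yl)benzaldehyde
Conditions: MOMCl (2.1 equiv), iPr2NEt, CH2Cl2, 0 °C
Reagents that add atoms: chloromethyl methyl ether, COCCl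
Why: Williamson-type O-alkylation should protect the 4-OH and one of the two equivalent ortho OH groups, while the last ortho OH stays locked in its hydrogen bond to the formyl oxygen and is left free for step 7.

Step 3
Reactants: 4 resorcinol
Product: 5 1,3-bis(methoxymethoxy)benzene
Conditions: NaH, MOMCl, DMF, 0 °C to rt
Reagents that add atoms: chloromethyl methyl ether, COCCl
Why: Williamson ether synthesis on the bis-phenoxide installs the two MOM ethers that later direct both lithiations.

Step 4
Reactants: 5 1,3-bis(methoxymethoxy)benzene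
Product: 7 1,3-bis(methoxymethoxy)-2-(3-methylbut-2-en-1-yl)benzene, via aryllithium 6 (not isolated)
Conditions: n-BuLi, THF, 0 °C to rt; then CuBr·SMe2 (10 mol %), prenyl bromide, −78 °C to rt
Reagents that add atoms: prenyl bromide (1-bromo-3-methylbut-2-ene), CC(C)=CCBr
Why: Directed ortho-metalation should take place at C2 between the two cooperating OMOM groups, and copper-catalysed SN2 allylation of the aryllithium with prenyl bromide should give the linear prenyl arene.

Step 5
Reactants: 7 1,3-bis(methoxymethoxy)-2-(3-methylbut-2-en-1-yl)benzene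
Product: 9 methyl 2,4-bis(methoxymethoxy)-3-(3-methylbut-2-en-1-yl)benzoate, via aryllithium 8 (not isolated)
Conditions: n-BuLi, TMEDA, THF, −20 to 0 °C; then added to ClCO2Me (3 equiv), THF, −78 °C
Reagents that add atoms: methyl chloroformate, COC(Cl)=O
Why: A second directed ortho-metalation at C4 (equivalent to C6), the remaining position next to an OMOM group, and acylation of the aryllithium by inverse addition to excess methyl chloroformate should give the benzoate.

Step 6
Reactants: 9 methyl 2,4-bis(methoxymethoxy)-3-(3-methylbut-2-en-1-yl)benzoate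
Product: 10 1-[2,4-bis(methoxymethoxy)-3-(3-methylbut-2-en-1-yl)phenyl]-2-[dimethyl(oxo)-λ6-sulfanylidene]ethan-1-one (β-keto sulfoxonium ylide)
Conditions: Me3S(O)I (3 equiv), KOtBu (3 equiv), THF, reflux; then 9, reflux
Reagents that add atoms: trimethylsulfoxonium iodide, C[S+](C)(C)=O.[I-]
Why: Acyl substitution of the methyl ester by dimethylsulfoxonium methylide (Corey–Chaykovsky reagent) should stop at the carbonyl-stabilised β-keto sulfoxonium ylide, a bench-stable carbene precursor.

Step 7
Reactants: 3 2-hydroxy-4,6-bis(methoxymethoxy)-3,5-bis(3-methylbut-2-en-1-yl)benzaldehyde; 10 β-keto sulfoxonium ylide of ring B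
Product: 12 2-[2,4-bis(methoxymethoxy)-3-(3-methylbut-2-en-1-yl)phenyl]-5,7-bis(methoxymethoxy)-6,8-bis(3-methylbut-2-en-1-yl)-4H-chromen-4-one, via 1,3-diketone 11 (not isolated)
Conditions: [Cp*Rh(MeCN)3](SbF6)2 (5 mol %), NaOAc (20 mol %), PivOH (1 equiv), 1,2-dichloroethane, 80 °C
Reagents that add atoms: none
Why: The free 2-OH of 3 should bind trivalent rhodium as a phenoxide and direct carboxylate-assisted cleavage of the formyl C–H bond to a five-membered acyl rhodacycle; ylide 10 then binds through carbon, loses dimethyl sulfoxide to give a rhodium carbene, and migratory insertion of the acyl group forms C3–C4, protonolysis releasing diketone 11. The same phenol then adds to the ring B ketone (6-exo-trig hemiketalisation) and water is lost, which forms O1–C2 and closes ring C as a 4-pyranone. The closest known reaction type is the Cp*Rh-catalysed annulation of salicylaldehydes with sulfoxonium ylides or α-diazo ketones to chromones. No stereocentre is formed, since C2 stays trigonal until step 8. The step needs formyl C–H insertion to win over O–H insertion of the carbene and over reaction at the prenyl double bonds, which chelation by the ortho phenoxide should secure. It also needs closure by the ring A oxygen only, which is secured because the 2-OH of 3 is the single free phenol (the ring B 2'-oxygen is a MOM ether), and the ylide carbon can only become C3 and its carbonyl carbon C2.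

Step 8
Reactants: 12 2-[2,4-bis(methoxymethoxy)-3-(3-methylbut-2-en-1-yl)phenyl]-5,7-bis(methoxymethoxy)-6,8-bis(3-methylbut-2-en-1-yl)-4H-chromen-4-one
Product: 14 (2S)-2-[2,4-bis(methoxymethoxy)-3-(3-methylbut-2-en-1-yl)phenyl]-5,7-bis(methoxymethoxy)-6,8-bis(3-methylbut-2-en-1-yl)chroman-4-one, via silyl enol ether 13 (not isolated)
Conditions: Cu(OAc)2 (5 mol %), (S)-DTBM-SEGPHOS (5.5 mol %), (EtO)2MeSiH (3 equiv), toluene, 0 °C to rt; then AcOH, H2O, THF, 0 °C
Reagents that add atoms: none
Why: Copper hydride conjugate reduction should add hydride to C2 of the 4-pyranone, the chiral bisphosphine selecting the face that gives (2S) (catalyst control, ligand hand to be confirmed on a model flavone), while the unactivated prenyl alkenes are not touched and the silyl enol ether is hydrolysed without base, so C2 is not exposed to retro-oxa-Michael opening.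

Step 9
Reactants: 14 (2S)-2-[2,4-bis(methoxymethoxy)-3-(3-methylbut-2-en-1-yl)phenyl]-5,7-bis(methoxymethoxy)-6,8-bis(3-methylbut-2-en-1-yl)chroman-4-one
Product: 15 (2S)-2-[2,4-dihydroxy-3-(3-methylbut-2-en-1-yl)phenyl]-5,7-dihydroxy-6,8-bis(3-methylbut-2-en-1-yl)chroman-4-one
Conditions: 3 M aq HCl, MeOH, 40 °C, short reaction time
Reagents that add atoms: none
Why: Acid-catalysed acetal exchange with methanol should remove all four MOM groups, the mild, short exposure being chosen so that the prenyl groups do not add to the liberated ortho phenols and the C2 centre, which racemises only by base-mediated ring opening, is kept.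

**Compound list**
1 | 2,4,6-trihydroxybenzaldehyde | O=Cc1c(O)cc(O)cc1O | starting material
2 | 2,4,6-trihydroxy-3,5-bis(3-methylbut-2-en-1-yl)benzaldehyde | O=Cc1c(O)c(CC=C(C)C)c(O)c(CC=C(C)C)c1O | intermediate
3 | 2-hydroxy-4,6-bis(methoxymethoxy)-3,5-bis(3-methylbut-2-en-1-yl)benzaldehyde | O=Cc1c(O)c(CC=C(C)C)c(OCOC)c(CC=C(C)C)c1OCOC | intermediate
4 | resorcinol | Oc1cccc(O)c1 | starting material
5 | 1,3-bis(methoxymethoxy)benzene | COCOc1cccc(OCOC)c1 | intermediate
6 | [2,6-bis(methoxymethoxy)phenyl]lithium (formed in the flask) | [Li]c1c(OCOC)cccc1OCOC | intermediate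
7 | 1,3-bis(methoxymethoxy)-2-(3-methylbut-2-en-1-yl)benzene | COCOc1cccc(OCOC)c1CC=C(C)C | intermediate
8 | [2,4-bis(methoxymethoxy)-3-(3-methylbut-2-en-1-yl)phenyl]lithium (formed in the flask) | [Li]c1ccc(OCOC)c(CC=C(C)C)c1OCOC | intermediate
9 | methyl 2,4-bis(methoxymethoxy)-3-(3-methylbut-2-en-1-yl)benzoate | COC(=O)c1ccc(OCOC)c(CC=C(C)C)c1OCOC | intermediate
10 | 1-[2,4-bis(methoxymethoxy)-3-(3-methylbut-2-en-1-yl)phenyl]-2-[dimethyl(oxo)-λ6-sulfanylidene]ethan-1-one | CS(C)(=O)=CC(=O)c1ccc(OCOC)c(CC=C(C)C)c1OCOC | intermediate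
11 | 1-[2,4-bis(methoxymethoxy)-3-(3-methylbut-2-en-1-yl)phenyl]-3-[2-hydroxy-4,6-bis(methoxymethoxy)-3,5-bis(3-methylbut-2-en-1-yl)phenyl]propane-1,3-dione (formed in the flask) | CC(C)=CCc1c(OCOC)ccc(C(=O)CC(=O)c2c(O)c(CC=C(C)C)c(OCOC)c(CC=C(C)C)c2OCOC)c1OCOC | intermediate
12 | 2-[2,4-bis(methoxymethoxy)-3-(3-methylbut-2-en-1-yl)phenyl]-5,7-bis(methoxymethoxy)-6,8-bis(3-methylbut-2-en-1-yl)-4H-chromen-4-one | CC(C)=CCc1c(OCOC)ccc(-c2cc(=O)c3c(OCOC)c(CC=C(C)C)c(OCOC)c(CC=C(C)C)c3o2)c1OCOC | intermediate
13 | (2S)-4-{[diethoxy(methyl)silyl]oxy}-2-[2,4-bis(methoxymethoxy)-3-(3-methylbut-2-en-1-yl)phenyl]-5,7-bis(methoxymethoxy)-6,8-bis(3-methylbut-2-en-1-yl)-2H-chromene (formed in the flask) | CC(C)=CCc1c(OCOC)ccc([C@@H]2C=C(O[Si](C)(OCC)OCC)c3c(OCOC)c(CC=C(C)C)c(OCOC)c(CC=C(C)C)c3O2)c1OCOC | intermediate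
14 | (2S)-2-[2,4-bis(methoxymethoxy)-3-(3-methylbut-2-en-1-yl)phenyl]-5,7-bis(methoxymethoxy)-6,8-bis(3-methylbut-2-en-1-yl)chroman-4-one | CC(C)=CCc1c(OCOC)ccc([C@@H]2CC(=O)c3c(OCOC)c(CC=C(C)C)c(OCOC)c(CC=C(C)C)c3O2)c1OCOC | intermediate
15 | (2S)-2-[2,4-dihydroxy-3-(3-methylbut-2-en-1-yl)phenyl]-5,7-dihydroxy-6,8-bis(3-methylbut-2-en-1-yl)chroman-4-one | CC(C)=CCc1c(O)ccc([C@@H]2CC(=O)c3c(O)c(CC=C(C)C)c(O)c(CC=C(C)C)c3O2)c1O | target

**Step count and risks**
Total step count: 9. Longest linear sequence: 7 steps (steps 3, 4, 5, 6, 7, 8, 9, from resorcinol).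

Steps most likely to fail:

1. Step 7. The cationic rhodium catalyst or the acid may add the free 2-OH of 3 across its neighbouring prenyl double bond before C–H activation. The carbene may also insert into the O–H bond, the acyl rhodium intermediate may lose CO, or the dehydrative closure may stall at the diketone. Fallback (ynone route, from 3 and 7, back at 12): 7 is lithiated as in step 5 (aryllithium 8) and quenched with DMF to give 2,4-bis(methoxymethoxy)-3-(3-methylbut-2-en-1-yl)benzaldehyde F1. Seyferth–Gilbert homologation with dimethyl (1-diazo-2-oxopropyl)phosphonate (Ohira–Bestmann reagent), K2CO3, MeOH should give 1-ethynyl-2,4-bis(methoxymethoxy)-3-(3-methylbut-2-en-1-yl)benzene F2. n-BuLi in THF at −78 °C converts it into the lithium acetylide F3, used at 2.2 equiv because the first equivalent deprotonates the phenol of 3. Addition to the formyl group of 3 should give the racemic propargylic alcohol 1-[2-hydroxy-4,6-bis(methoxymethoxy)-3,5-bis(3-methylbut-2-en-1-yl)phenyl]-3-[2,4-bis(methoxymethoxy)-3-(3-methylbut-2-en-1-yl)phenyl]prop-2-yn-1-ol F4, which forms C3–C4. MnO2 in CH2Cl2 should oxidise this benzylic, propargylic alcohol to the corresponding prop-2-yn-1-one F5. K2CO3 in dry acetone should then close ring C by 6-endo-dig addition of the phenoxide to the ynone (O1–C2) and give flavone 12.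

2. Step 8. Hydride transfer to the hindered, electron-rich β-carbon C2 may be slow, 1,2-reduction of the carbonyl may compete, and facial discrimination by the ligand may be poor. Fallback (racemic reduction and kinetic resolution, from 12, back at 14): LiBH(s-Bu)3 in THF at −78 °C should give, by unselective 1,4-hydride addition, the racemic 2-[2,4-bis(methoxymethoxy)-3-(3-methylbut-2-en-1-yl)phenyl]-5,7-bis(methoxymethoxy)-6,8-bis(3-methylbut-2-en-1-yl)chroman-4-one F6. Asymmetric transfer hydrogenation with [Cp*RhCl((R,R)-TsDPEN)] and HCO2H/Et3N in EtOAc, stopped near half conversion, should reduce only the (2R)-ketone, to the cis alcohol (2R,4R)-2-[2,4-bis(methoxymethoxy)-3-(3-methylbut-2-en-1-yl)phenyl]-5,7-bis(methoxymethoxy)-6,8-bis(3-methylbut-2-en-1-yl)chroman-4-ol F7. The unreacted (2S)-ketone is 14 and is separated by chromatography; the catalyst antipode is chosen so that the (2R)-ketone is the fast-reacting one.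

3. Step 1. The ambident phloroglucinol anion may lose regiocontrol: O-alkylation, mono- and tri-alkylation, and geminal dialkylation with dearomatisation. Fallback (ether formation and Claisen rearrangement, from 1, back at 3): MOMCl (1.0 equiv) and iPr2NEt in CH2Cl2 at 0 °C should protect the non-chelated 4-OH and give 2,6-dihydroxy-4-(methoxymethoxy)benzaldehyde F8. Pd(PPh3)4 (zerovalent palladium) with methyl 2-methylbut-3-en-2-yl carbonate in THF at 0 °C should give the bis(tertiary allyl) ether 4-(methoxymethoxy)-2,6-bis[(2-methylbut-3-en-2-yl)oxy]benzaldehyde F9. Heating in N,N-diethylaniline at 160 °C should move both groups to the only free ortho positions, C3 and C5, by aromatic Claisen rearrangement and give 2,6-dihydroxy-4-(methoxymethoxy)-3,5-bis(3-methylbut-2-en-1-yl)benzaldehyde F10. MOMCl (1.0 equiv) and iPr2NEt then etherify one of the two equivalent ortho OH groups and give 3.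

Further compounds
F1 | step 7 | 2,4-bis(methoxymethoxy)-3-(3-methylbut-2-en-1-yl)benzaldehyde | O=Cc1ccc(OCOC)c(CC=C(C)C)c1OCOC
F2 | step 7 | 1-ethynyl-2,4-bis(methoxymethoxy)-3-(3-methylbut-2-en-1-yl)benzene | C#Cc1ccc(OCOC)c(CC=C(C)C)c1OCOC
F3 | step 7 | {[2,4-bis(methoxymethoxy)-3-(3-methylbut-2-en-1-yl)phenyl]ethynyl}lithium | [Li]C#Cc1ccc(OCOC)c(CC=C(C)C)c1OCOC
F4 | step 7 | racemic 1-[2-hydroxy-4,6-bis(methoxymethoxy)-3,5-bis(3-methylbut-2-en-1-yl)phenyl]-3-[2,4-bis(methoxymethoxy)-3-(3-methylbut-2-en-1-yl)phenyl]prop-2-yn-1-ol | CC(C)=CCc1c(OCOC)ccc(C#CC(O)c2c(O)c(CC=C(C)C)c(OCOC)c(CC=C(C)C)c2OCOC)c1OCOC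
F5 | step 7 | 1-[2-hydroxy-4,6-bis(methoxymethoxy)-3,5-bis(3-methylbut-2-en-1-yl)phenyl]-3-[2,4-bis(methoxymethoxy)-3-(3-methylbut-2-en-1-yl)phenyl]prop-2-yn-1-one | CC(C)=CCc1c(OCOC)ccc(C#CC(=O)c2c(O)c(CC=C(C)C)c(OCOC)c(CC=C(C)C)c2OCOC)c1OCOC
F6 | step 8 | racemic 2-[2,4-bis(methoxymethoxy)-3-(3-methylbut-2-en-1-yl)phenyl]-5,7-bis(methoxymethoxy)-6,8-bis(3-methylbut-2-en-1-yl)chroman-4-one | CC(C)=CCc1c(OCOC)ccc(C2CC(=O)c3c(OCOC)c(CC=C(C)C)c(OCOC)c(CC=C(C)C)c3O2)c1OCOC
F7 | step 8 | (2R,4R)-2-[2,4-bis(methoxymethoxy)-3-(3-methylbut-2-en-1-yl)phenyl]-5,7-bis(methoxymethoxy)-6,8-bis(3-methylbut-2-en-1-yl)chroman-4-ol (2,4-cis) | CC(C)=CCc1c(OCOC)ccc([C@H]2C[C@@H](O)c3c(OCOC)c(CC=C(C)C)c(OCOC)c(CC=C(C)C)c3O2)c1OCOC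
F8 | step 1 | 2,6-dihydroxy-4-(methoxymethoxy)benzaldehyde | O=Cc1c(O)cc(OCOC)cc1O
F9 | step 1 | 4-(methoxymethoxy)-2,6-bis[(2-methylbut-3-en-2-yl)oxy]benzaldehyde | O=Cc1c(OC(C)(C)C=C)cc(OCOC)cc1OC(C)(C)C=C
F10 | step 1 | 2,6-dihydroxy-4-(methoxymethoxy)-3,5-bis(3-methylbut-2-en-1-yl)benzaldehyde | O=Cc1c(O)c(CC=C(C)C)c(OCOC)c(CC=C(C)C)c1O
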